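The route rests on disconnecting the C5–C10 bond of ring A. In the target, quaternary C10 (methyl and C9) sits next to C5 (H and C6) with the two ring-B arms trans. This is the pattern left when the enamine of an α-methyl aldehyde (C9 formyl on C10) adds to an (E)-enone whose β-carbon is C5. One chiral-primary-amine-catalysed 6-exo-trig Michael addition should therefore close ring A, form the C10 quaternary centre and C5, and fix the trans relationship and the absolute configuration. Its precursor is acyclic (E)-2,6,6-trimethyl-5,9-dioxoundec-7-enal, racemic at C10 and carried with the C3 ketone as a dioxolane.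

Key step: step 8

Numbering: drimane numbers of the target (C1–C11) are used for all intermediates; syn and anti are given relative to the C10 methyl group.

Design: the C3 carbonyl is carried as a 1,3-dioxolane from step 2 to step 14. In the key step this removes a 1,5-keto aldehyde that a primary amine could tie up as a cyclic aminal, leaves the formyl group as the only enamine-forming site, and places an axial oxygen on C3 that disfavours an axial C5 arm. Afterwards it lets ring B pass through hydride, KH and n-BuLi chemistry without a redox detour at C3. C7 and C9 are raised to the carbonyl level together in step 7, so no protecting group is needed before the key step.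

Assumption: the (R,R)-catalyst is taken to give the (7S,8R) product 16; the sense of induction of this new cyclisation cannot be guaranteed in advance, and the commercially available (S,S)-catalyst would be used if the mirror-image series were formed.

Step 1
Reactants: 1 methyl 2,2-dimethyl-3-oxobutanoate; 2 3-bromo-2-methylprop-1-ene
Product: 4 methyl 2,2,6-trimethyl-3-oxohept-6-enoate, via lithium enolate 3 (not isolated)
Conditions: LiN(iPr)2, THF, −78 °C; then 2, DMPU, −78 → 0 °C
Reagents that add atoms: none
Why: The acetyl methyl group is the only enolisable position of 1 (the other α-carbon is quaternary), so a single kinetic enolate forms and its SN2 alkylation by the allylic bromide (ketone enolate alkylation) builds the C2–C1 bond; no stereocentre is formed.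

Step 2
Reactants: 4 methyl 2,2,6-trimethyl-3-oxohept-6-enoate
Product: 5 methyl 2-methyl-2-[2-(3-methylbut-3-en-1-yl)-1,3-dioxolan-2-yl]propanoate
Conditions: (Me3SiOCH2)2, Me3SiOTf (cat.), CH2Cl2, −78 → −20 °C
Reagents that add atoms: 1,2-bis(trimethylsilyloxy)ethane, C[Si](C)(C)OCCO[Si](C)(C)C
Why: Noyori ketalisation is driven by formation of hexamethyldisiloxane and works on hindered ketones at low temperature without protic acid, so the 1,1-disubstituted alkene should not migrate and the ester is untouched.

Step 3
Reactants: 5 methyl 2-methyl-2-[2-(3-methylbut-3-en-1-yl)-1,3-dioxolan-2-yl]propanoate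
Product: 6 2-methyl-2-[2-(3-methylbut-3-en-1-yl)-1,3-dioxolan-2-yl]propan-1-ol
Conditions: LiAlH4, THF, 0 °C
Reagents that add atoms: none
Why: Hydride reduction of the neopentyl ester gives the primary alcohol while the dioxolane and the isolated alkene are inert to LiAlH4.

Step 4
Reactants: 6 2-methyl-2-[2-(3-methylbut-3-en-1-yl)-1,3-dioxolan-2-yl]propan-1-ol
Product: 7 2-methyl-2-[2-(3-methylbut-3-en-1-yl)-1,3-dioxolan-2-yl]propanal
Conditions: Dess–Martin periodinane, pyridine, CH2Cl2, 0 °C → rt
Reagents that add atoms: none
Why: Dess–Martin oxidation stops at the aldehyde, which has no α-hydrogen and so cannot enolise or self-condense, and pyridine buffers the acetic acid so that the ketal survives.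

Step 5
Reactants: 7 2-methyl-2-[2-(3-methylbut-3-en-1-yl)-1,3-dioxolan-2-yl]propanal; 8 diethyl (2-oxobutyl)phosphonate
Product: 10 (E)-6-methyl-6-[2-(3-methylbut-3-en-1-yl)-1,3-dioxolan-2-yl]hept-4-en-3-one, via sodium phosphonate carbanion 9 (not isolated)
Conditions: NaH, THF, 0 °C; then 7, 0 °C → rt
Reagents that add atoms: none
Why: Horner–Wadsworth–Emmons olefination with the stabilised β-ketophosphonate anion is reactive enough for the hindered, non-enolisable aldehyde and should give the (E)-enone, the usual outcome for stabilised phosphonates.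

Step 6
Reactants: 10 (E)-6-methyl-6-[2-(3-methylbut-3-en-1-yl)-1,3-dioxolan-2-yl]hept-4-en-3-one
Product: 12 (E)-6-[2-(4-hydroxy-3-methylbutyl)-1,3-dioxolan-2-yl]-6-methylhept-4-en-3-ol, via bis-borane adduct 11 (not isolated)
Conditions: 9-BBN (3 equiv), THF, 0 °C → rt; then NaOH, H2O2, 0 °C → rt
Reagents that add atoms: hydrogen peroxide, OO
Why: 9-BBN reduces conjugated enones by 1,2-addition and hydroborates the unhindered 1,1-disubstituted alkene at its terminal carbon (anti-Markovnikov hydroboration–oxidation) while the hindered internal alkene is left alone; the two new stereocentres form as mixtures and are both erased later (C7 in step 7, C10 in the enamine of step 8).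

Step 7
Reactants: 12 (E)-6-[2-(4-hydroxy-3-methylbutyl)-1,3-dioxolan-2-yl]-6-methylhept-4-en-3-ol
Product: 13 (E)-2-methyl-4-{2-[(3E)-2-methyl-5-oxohept-3-en-2-yl]-1,3-dioxolan-2-yl}butanal
Conditions: Dess–Martin periodinane (3 equiv), pyridine, CH2Cl2, 0 °C → rt
Reagents that add atoms: none
Why: One Dess–Martin oxidation converts the primary alcohol into the C9 aldehyde and the allylic alcohol into the C7 enone under buffered conditions that keep the ketal, giving the 5-ethylene ketal of (E)-2,6,6-trimethyl-5,9-dioxoundec-7-enal.

Step 8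
Reactants: 13 (E)-2-methyl-4-{2-[(3E)-2-methyl-5-oxohept-3-en-2-yl]-1,3-dioxolan-2-yl}butanal
Product: 16 (7S,8R)-6,6,8-trimethyl-7-(2-oxobutyl)-1,4-dioxaspiro[4.5]decane-8-carbaldehyde, via enamine 14 (not isolated), via cyclised imine 15 (not isolated)
Conditions: 1-[(1R,2R)-2-aminocyclohexyl]-3-[3,5-bis(trifluoromethyl)phenyl]thiourea (20 mol %), PhCO2H (20 mol %), H2O (2 equiv), toluene, rt → 40 °C
Reagents that add atoms: none
Why: Proposed new method: the primary amine condenses with the α-methyl aldehyde of 13 to give the (E)-enamine 14, which erases the racemic C10, and C10 then adds to the enone β-carbon C5 while the thiourea hydrogen-bonds the C7 carbonyl; proton transfer gives imine 15, whose hydrolysis releases 16 and the amine. The closest known reaction type is the amine-catalysed intramolecular Michael addition of formyl enones to trans-disubstituted carbocycles, and primary amines are known to carry α-branched aldehydes through intermolecular conjugate additions that form quaternary centres, but the two have not been combined in a six-membered ring closure. Ring A (C10, C1, C2, C3, C4, C5) closes in the 6-exo-trig mode through a chair-like transition state. C10 is set by the enamine face that the chiral diamine leaves open, and C5 by the chair in which the enamine carbon C9 and the C6 enone arm are both equatorial, which puts C9 and C6 trans and the C10 methyl axial. The step needs this trans diastereoselectivity and reaction through the aldehyde enamine only: the C4 gem-dimethyl group folds the chain, the axial dioxolane oxygen on C3 penalises an axial C5 arm, and the ketal removes the second carbonyl that could bind the amine or enolise.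

Step 9
Reactants: 16 (7S,8R)-6,6,8-trimethyl-7-(2-oxobutyl)-1,4-dioxaspiro[4.5]decane-8-carbaldehyde
Product: 18 3,3-(ethylenedioxy)drim-8-en-7-one (C5–H anti to C10–CH3), via aldol 17 (not isolated)
Conditions: KOH (cat.), MeOH, 0 °C → rt
Reagents that add atoms: none
Why: The aldehyde has no α-hydrogen, and of the ketone α-carbons only C8 can reach it through a six-membered ring (C6 would give a cyclobutane), so intramolecular aldol addition and E1cB dehydration (the ring-closing half of a Robinson annulation) should give the C8=C9 enone of ring B; C5 and C10 are not enolisable and keep their configuration.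

Step 10
Reactants: 18 3,3-(ethylenedioxy)drim-8-en-7-one (C5–H anti to C10–CH3)
Product: 19 3,3-(ethylenedioxy)drim-8-en-7-ol (C7–OH syn to C10–CH3)
Conditions: NaBH4, CeCl3·7H2O, MeOH, −78 → −20 °C
Reagents that add atoms: none
Why: Luche reduction gives 1,2-reduction only, and hydride should add axially to C7 from the face of the axial C5–H, opposite the axial C10 methyl, as in trans-fused 1-en-3-one steroids, which places the C7 hydroxyl equatorial and syn to the C10 methyl.

Step 11
Reactants: 19 3,3-(ethylenedioxy)drim-8-en-7-ol (C7–OH syn to C10–CH3)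
Product: 20 7-[(tributylstannyl)methoxy]-3,3-(ethylenedioxy)drim-8-ene (C7–O syn to C10–CH3)
Conditions: KH, THF, 0 °C; then Bu3SnCH2I, 18-crown-6, rt
Reagents that add atoms: tributyl(iodomethyl)stannane, CCCC[Sn](CCCC)(CCCC)CI
Why: Williamson etherification of the potassium alkoxide with the reactive iodomethylstannane gives the stannylmethyl ether needed for the rearrangement without touching any stereocentre.

Step 12
Reactants: 20 7-[(tributylstannyl)methoxy]-3,3-(ethylenedioxy)drim-8-ene (C7–O syn to C10–CH3)
Product: 22 3,3-(ethylenedioxy)drim-7-en-11-ol (C9–CH2OH syn to C10–CH3), via alkoxymethyllithium 21 (not isolated)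
Conditions: n-BuLi, THF, −78 → −20 °C; then H2O
Reagents that add atoms: none
Why: Tin–lithium exchange gives the α-alkoxymethyl carbanion, which undergoes the suprafacial [2,3]-Wittig–Still rearrangement, carrying the CH2O unit from the C7 oxygen to C9 on the same face (syn to the C10 methyl) and moving the double bond to C7=C8; C9 is thus set by chirality transfer from C7.

Step 13
Reactants: 22 3,3-(ethylenedioxy)drim-7-en-11-ol (C9–CH2OH syn to C10–CH3); 23 umbelliferone
Product: 24 7-{[3,3-(ethylenedioxy)drim-7-en-11-yl]oxy}-2H-chromen-2-one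
Conditions: PPh3, diisopropyl azodicarboxylate, THF, 0 °C → rt
Reagents that add atoms: none
Why: Mitsunobu etherification couples the primary alcohol with the acidic phenol under neutral conditions by SN2 at C11, which is not a stereocentre, and the ketal, alkene and lactone are inert.

Step 14
Reactants: 24 7-{[3,3-(ethylenedioxy)drim-7-en-11-yl]oxy}-2H-chromen-2-one
Product: 25 7-[(3-oxodrim-7-en-11-yl)oxy]-2H-chromen-2-one
Conditions: 1 M HCl, THF, rt
Reagents that add atoms: water, O
Why: Acid-catalysed hydrolysis of the hindered dioxolane should be fast under mild aqueous acid that leaves the aryl ether, the lactone and the trisubstituted alkene intact.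

Step 15
Reactants: 25 7-[(3-oxodrim-7-en-11-yl)oxy]-2H-chromen-2-one
Product: 27 7-[(2-hydroxy-3-oxodrim-7-en-11-yl)oxy]-2H-chromen-2-one (C2–OH anti to C10–CH3), via potassium enolate 26 (not isolated)
Conditions: KN(SiMe3)2, THF, −78 °C; then 3-phenyl-2-(phenylsulfonyl)oxaziridine, −78 °C; then AcOH
Reagents that add atoms: 3-phenyl-2-(phenylsulfonyl)oxaziridine, O=S(=O)(c1ccccc1)N1OC1c1ccccc1
Why: The ketone can enolise only toward C2 (C4 is quaternary), and Davis hydroxylation of the potassium enolate should occur on the face opposite the two axial methyl groups (on C4 and C10), giving the equatorial C2 hydroxyl anti to the C10 methyl; the non-nucleophilic base at −78 °C should spare the coumarin and the oxaziridine spares the alkene.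

Step 16
Reactants: 27 7-[(2-hydroxy-3-oxodrim-7-en-11-yl)oxy]-2H-chromen-2-one (C2–OH anti to C10–CH3)
Product: 28 7-{[(2S,3S,5S,9R,10R)-2,3-dihydroxydrim-7-en-11-yl]oxy}-2H-chromen-2-one
Conditions: NaBH4, MeOH/CH2Cl2, −20 → 0 °C
Reagents that add atoms: none
Why: Hydride reduction of the ketol should deliver hydride axially to C3 from the face opposite the axial C4 and C10 methyl groups, as in 4,4-dimethyl-3-oxo terpenoids, giving the equatorial C3 hydroxyl syn to the C10 methyl and trans to the C2 hydroxyl; the coumarin lactone is not reduced at low temperature.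

Compound list
1 | methyl 2,2-dimethyl-3-oxobutanoate | COC(=O)C(C)(C)C(C)=O | starting material
2 | 3-bromo-2-methylprop-1-ene | C=C(C)CBr | starting material
3 | lithium enolate of 1 (lithium 4-methoxy-3,3-dimethyl-4-oxobut-1-en-2-olate) | [Li]OC(=C)C(C)(C)C(=O)OC | intermediate
4 | methyl 2,2,6-trimethyl-3-oxohept-6-enoate | COC(=O)C(C)(C)C(=O)CCC(C)=C | intermediate
5 | methyl 2-methyl-2-[2-(3-methylbut-3-en-1-yl)-1,3-dioxolan-2-yl]propanoate | COC(=O)C(C)(C)C1(CCC(C)=C)OCCO1 | intermediate
6 | 2-methyl-2-[2-(3-methylbut-3-en-1-yl)-1,3-dioxolan-2-yl]propan-1-ol | OCC(C)(C)C1(CCC(C)=C)OCCO1 | intermediate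
7 | 2-methyl-2-[2-(3-methylbut-3-en-1-yl)-1,3-dioxolan-2-yl]propanal | O=CC(C)(C)C1(CCC(C)=C)OCCO1 | intermediate
8 | diethyl (2-oxobutyl)phosphonate | CCC(=O)CP(=O)(OCC)OCC | starting material
9 | sodium salt of the carbanion of 8 | [Na+].CCC(=O)[CH-]P(=O)(OCC)OCC | intermediate
10 | (E)-6-methyl-6-[2-(3-methylbut-3-en-1-yl)-1,3-dioxolan-2-yl]hept-4-en-3-one | CCC(=O)/C=C/C(C)(C)C1(CCC(C)=C)OCCO1 | intermediate
11 | bis-borane adduct of 10 (C7 O-borinate and C9 B-alkyl of 9-borabicyclo[3.3.1]nonane, stereoisomer mixture) | CCC(OB1C2CCCC1CCC2)/C=C/C(C)(C)C1(CCC(C)CB2C3CCCC2CCC3)OCCO1 | intermediate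
12 | (E)-6-[2-(4-hydroxy-3-methylbutyl)-1,3-dioxolan-2-yl]-6-methylhept-4-en-3-ol (mixture of racemic diastereomers) | CCC(O)/C=C/C(C)(C)C1(CCC(C)CO)OCCO1 | intermediate
13 | (E)-2-methyl-4-{2-[(3E)-2-methyl-5-oxohept-3-en-2-yl]-1,3-dioxolan-2-yl}butanal, the 5-ethylene ketal of (E)-2,6,6-trimethyl-5,9-dioxoundec-7-enal, racemic at C10 | CCC(=O)/C=C/C(C)(C)C1(CCC(C)C=O)OCCO1 | intermediate
14 | (E)-enamine of 13 with the (R,R)-aminothiourea catalyst | CCC(=O)/C=C/C(C)(C)C1(CC/C(C)=C/N[C@@H]2CCCC[C@H]2NC(=S)Nc2cc(C(F)(F)F)cc(C(F)(F)F)c2)OCCO1 | intermediate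
15 | cyclised imine of 16 with the (R,R)-aminothiourea catalyst | CCC(=O)C[C@@H]1C(C)(C)C2(OCCO2)CC[C@@]1(C)C=N[C@@H]1CCCC[C@H]1NC(=S)Nc1cc(C(F)(F)F)cc(C(F)(F)F)c1 | intermediate
16 | (7S,8R)-6,6,8-trimethyl-7-(2-oxobutyl)-1,4-dioxaspiro[4.5]decane-8-carbaldehyde (C9 formyl and C6 arm trans; drimane C5 S, C10 R) | CCC(=O)C[C@@H]1C(C)(C)C2(OCCO2)CC[C@@]1(C)C=O | intermediate
17 | aldol, 3,3-(ethylenedioxy)-9-hydroxydriman-7-one (C8 and C9 unassigned) | CC1C(O)[C@]2(C)CCC3(OCCO3)C(C)(C)[C@H]2CC1=O | intermediate
18 | 3,3-(ethylenedioxy)drim-8-en-7-one, trans-fused, C5–H anti to C10–CH3 | CC1=C[C@]2(C)CCC3(OCCO3)C(C)(C)[C@H]2CC1=O | intermediate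
19 | 3,3-(ethylenedioxy)drim-8-en-7-ol, C7–OH syn to C10–CH3 (7R) | CC1=C[C@]2(C)CCC3(OCCO3)C(C)(C)[C@H]2C[C@H]1O | intermediate
20 | 7-[(tributylstannyl)methoxy]-3,3-(ethylenedioxy)drim-8-ene, C7–O syn to C10–CH3 | CC1=C[C@]2(C)CCC3(OCCO3)C(C)(C)[C@H]2C[C@H]1OC[Sn](CCCC)(CCCC)CCCC | intermediate
21 | alkoxymethyllithium from 20 | CC1=C[C@]2(C)CCC3(OCCO3)C(C)(C)[C@H]2C[C@H]1OC[Li] | intermediate
22 | 3,3-(ethylenedioxy)drim-7-en-11-ol, C9–CH2OH syn to C10–CH3, C5–H anti | CC1=CC[C@@H]2C(C)(C)C3(OCCO3)CC[C@@]2(C)[C@@H]1CO | intermediate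
23 | umbelliferone (7-hydroxy-2H-chromen-2-one) | Oc1ccc2ccc(=O)oc2c1 | starting material
24 | 7-{[3,3-(ethylenedioxy)drim-7-en-11-yl]oxy}-2H-chromen-2-one, ring configuration as in 22 | CC1=CC[C@@H]2C(C)(C)C3(OCCO3)CC[C@@]2(C)[C@@H]1COc1ccc2ccc(=O)oc2c1 | intermediate
25 | 7-[(3-oxodrim-7-en-11-yl)oxy]-2H-chromen-2-one, ring configuration as in 22 | CC1=CC[C@@H]2C(C)(C)C(=O)CC[C@@]2(C)[C@@H]1COc1ccc2ccc(=O)oc2c1 | intermediate
26 | potassium C2=C3 enolate of 25 | CC1=CC[C@@H]2C(C)(C)C(O[K])=CC[C@@]2(C)[C@@H]1COc1ccc2ccc(=O)oc2c1 | intermediate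
27 | 7-[(2-hydroxy-3-oxodrim-7-en-11-yl)oxy]-2H-chromen-2-one, C2–OH equatorial and anti to C10–CH3 | CC1=CC[C@@H]2C(C)(C)C(=O)[C@@H](O)C[C@@]2(C)[C@@H]1COc1ccc2ccc(=O)oc2c1 | intermediate
28 | 7-{[(2S,3S,5S,9R,10R)-2,3-dihydroxydrim-7-en-11-yl]oxy}-2H-chromen-2-one (CNP0124364.1) | CC1=CC[C@@H]2C(C)(C)[C@H](O)[C@@H](O)C[C@@]2(C)[C@@H]1COc1ccc2ccc(=O)oc2c1 | target

Total step count: 16.
Longest linear sequence: 16 steps, from 1 to 28; 2, 8 and 23 are purchased and enter directly.

Steps most likely to fail

Step 8. The bond between the two congested carbons may form slowly, through the wrong enamine geometry or with cis closure, or the catalytic amine may be held up in side equilibria, so that rate, diastereoselectivity or enantioselectivity falls short. The fallback keeps the same bond construction but uses known stoichiometric auxiliary chemistry. It sets out from 13: condensation with (S)-1-phenylethylamine over molecular sieves should give the aldimine F1. On warming, its secondary-enamine tautomer should add to the tethered enone through the compact aza-ene-type transition state of the Pfau–d'Angelo chiral-imine Michael reaction, giving the cyclised imine F2. Hydrolysis with aqueous acetic acid comes back to the route at 16. The enantiomer of the amine is chosen to give the required series.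

Step 12. Because the C7–O bond is pseudo-equatorial, the carbanion may undergo a [1,2]-shift or be protonated faster than it rearranges, and the new bond has to form next to the quaternary C10. The fallback replaces the carbanion by a neutral thermal rearrangement. It sets out from 19: heating with N,N-dimethylformamide dimethyl acetal in xylene (Büchi [2,3]-rearrangement of the alkoxy(dimethylamino)carbene) should transfer a carbamoyl carbon from the C7 oxygen to C9 on the same face and give the β,γ-unsaturated N,N-dimethylamide F3. Reduction of the amide with LiH2NBH3 comes back to the route at 22.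

Step 15. The amide base or the enolate may attack the coumarin lactone, or the sulfonimine by-product may trap the enolate, so that hydroxylation is incomplete or unclean. The fallback changes the order so that ring A is finished before the coumarin is attached. It sets out from 22: hydrolysis of the ketal with 1 M HCl in THF should give the keto alcohol F4. Hydroxylation of its dianion with KN(SiMe3)2 and the same oxaziridine should give the ketol F5, and NaBH4 should give the triol F6. Treatment with 2-methoxypropene and pyridinium p-toluenesulfonate protects the trans-diol as the acetonide F7. Mitsunobu coupling with 23 should give the aryl ether acetonide F8, and aqueous acetic acid removes the acetonide and comes back to the route at 28.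

Further compounds
F1 | step 8 | aldimine of 13 with (S)-1-phenylethylamine | CCC(=O)/C=C/C(C)(C)C1(CCC(C)C=N[C@@H](C)c2ccccc2)OCCO1
F2 | step 8 | cyclised (S)-1-phenylethyl imine of 16 | CCC(=O)C[C@@H]1C(C)(C)C2(OCCO2)CC[C@@]1(C)C=N[C@@H](C)c1ccccc1
F3 | step 12 | 3,3-(ethylenedioxy)-N,N-dimethyldrim-7-ene-11-carboxamide (C11 amide carbon on C9, syn to C10–CH3) | CC1=CC[C@@H]2C(C)(C)C3(OCCO3)CC[C@@]2(C)[C@@H]1C(=O)N(C)C
F4 | step 15 | 11-hydroxydrim-7-en-3-one | CC1=CC[C@@H]2C(C)(C)C(=O)CC[C@@]2(C)[C@@H]1CO
F5 | step 15 | 2,11-dihydroxydrim-7-en-3-one (C2–OH anti to C10–CH3) | CC1=CC[C@@H]2C(C)(C)C(=O)[C@@H](O)C[C@@]2(C)[C@@H]1CO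
F6 | step 15 | (2S,3S,5S,9R,10R)-drim-7-ene-2,3,11-triol | CC1=CC[C@@H]2C(C)(C)[C@H](O)[C@@H](O)C[C@@]2(C)[C@@H]1CO
F7 | step 15 | 2,3-O-isopropylidene derivative of F6 | CC1=CC[C@@H]2C(C)(C)[C@@H]3OC(C)(C)O[C@H]3C[C@@]2(C)[C@@H]1CO
F8 | step 15 | 2,3-O-isopropylidene derivative of 28 | CC1=CC[C@@H]2C(C)(C)[C@@H]3OC(C)(C)O[C@H]3C[C@@]2(C)[C@@H]1COc1ccc2ccc(=O)oc2c1
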